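## Analysis of the target

1. The target is a germacranolide: a cyclodeca-1(10),4-diene (ring A, C1–C10) fused through the C7–C8 bond to an α-methylene-γ-butyrolactone (ring B: O–C8–C7–C11–C12, exocyclic C11=C13), that is a 12,8-olide. Germacrane numbering is used throughout, with C14 on C10 and C15 on C4.
2. Ring A holds a 1,5-diene with opposite ring geometries. In C1=C10, C9 and C2 are cis (C14 trans to C2, CIP E). In C4=C5, C3 and C6 are trans (C15 cis to C6, CIP Z).
3. The only stereocentres are C7 (R) and C8 (S). They are adjacent, H7 and H8 are trans (trans-fused lactone), and both lie on the one bond that rings A and B share.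
4. O14 and O15 are primary allylic oxygens with different acyl groups: an acetate and a 2-(hydroxymethyl)acrylate whose own primary hydroxyl is free.
5. Sensitive functions are two Michael acceptors, allylic esters that zerovalent metals can ionise, base-labile esters, and a cyclodeca-1,5-diene that can undergo Cope rearrangement on heating or transannular cyclisation in acid.
6. Three things make the synthesis hard: closing a strained ten-membered ring that contains two trisubstituted alkenes of defined and opposite geometry; setting C7 and C8 in absolute terms with no other stereocentre to lean on; and telling O14 from O15.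
7. The feature the plan exploits is the C7–C8 bond. C8 is at the aldehyde oxidation level and C7 is the γ-carbon of the C13–C11(C12)=C7 allyl unit, both electrophilic in simple precursors. One reductive, polarity-reversed event can therefore close ring A, prepare ring B and set both stereocentres.

## Retrosynthetic reasoning

**26 to 25.** Only the silyl ether on the acrylate hydroxyl is removed at the end. Both acyl groups are already in place in 25, so no acylation has to be run on the macrocycle with its two Michael acceptors.

**25 to 22 (key disconnection).** The C7–C8 bond and the O8–C12 lactone bond are cut. This is the only bond that carries both stereocentres and belongs to both rings, so cutting it turns the bicyclic target into the achiral, acyclic bromo aldehyde 22. The forward reaction has to join two electrophilic carbons (the enoate γ-carbon C7 and the aldehyde carbon C8) by reduction of the allylic bromide to an allylchromium species. It must do so at high dilution, anti-selectively and under ligand control of the absolute configuration, via 23 and 24.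

**22 to 19.** The C8 aldehyde is β,γ-unsaturated and is unmasked last from the acetal 21. The allylic bromide of 21 comes from the carbinol 20 by allylic transposition. Carbinol 20 comes from aldehyde 19 and a three-carbon acrylate α-anion equivalent, which brings in C11, C12 and C13 in one step.

**19 to 13 and 16.** The O15 ester bond is cut (19 from 18 from 17). In 13, O14 is already acetylated and O7 is silylated, so O15 is the only free hydroxyl. The two allylic oxygens are distinguished by construction, because they come from different fragments. Acid 16 comes from 14.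

**13 to 11 and 4.** The C3–C4 bond (sp3–sp2) is cut. The forward reaction is a B-alkyl Suzuki–Miyaura coupling through borane 12. Each fragment holds one trisubstituted alkene whose geometry is fixed before the union.

**4 to 1.** The C4=C5 geometry (C15 cis to C6) is taken from a six-membered ring. In lactone 2, C15 (the carbonyl carbon) and C6 are ring members and therefore cis, and the iodine marks C4 for the coupling. Reduction (3) and monosilylation give 4.

**11 to 7 and 8; 7 to 5 and 6.** C1=C10 is cut by a Horner–Wadsworth–Emmons disconnection (11 from 10 from 9). The ester that becomes C14 ends up trans to C2, and C8 travels as a dimethyl acetal from 6.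

## Alternatives that were turned down

**Alternative 1:** the textbook route. Cut the C4=C5 alkene and close ring A by ring-closing metathesis. The trans-lactone with both stereocentres would be made first by an intermolecular asymmetric allylation–lactonisation and elaborated to triene A1. A1 would be closed with a second-generation Grubbs catalyst to give 25. Turned down for these reasons:
- Metathesis would have to form a trisubstituted alkene in a ten-membered ring from a 1,1-disubstituted alkene, which is slow.
- The geometry would be set by ring strain, which favours the ring-cis alkene, whereas C4=C5 must be ring-trans.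
- The acrylate and the methylidene lactone are competing alkenes, and dimers are the usual outcome for this ring size.
- The ring closure would add no stereochemistry, so the route is longer and carries its risk in a step that builds little.

**Alternative 2:** cut the transannular C5–C10 bond of the 1,5-diene (Cope retron). A cis-1,2-dialkenylcyclohexanol A2 would undergo anionic oxy-Cope ring expansion (KN(SiMe3)2, 18-crown-6). The C10 enolate would be trapped as enol triflate A3, and C14 brought in by palladium-catalysed carbonylation. Turned down for these reasons: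
- The ring-cis C1=C10 and ring-trans C4=C5 require a chair transition state with C9 axial on C10 and C6 equatorial on C5. That places C9 in a 1,3-diaxial clash with the C15-bearing C4.
- It also requires the one diastereomer of A2 in which the vinyl group is cis to an axial C5 alkenyl group. Vinyl addition to the parent ketone should come from the opposite face.
- The enolate sits next to the C8 oxygen and can equilibrate and eliminate it.
- C14, O14, C12 and both esters would all have to be adjusted after the key step, so the sequence would be clearly longer.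

**Alternative 3:** cut C2–C3, the bond between the two allylic carbons. The bis(allylic bromide) A4, with the lactone in place, would be closed by reductive allyl–allyl coupling with zerovalent nickel (Ni(CO)4) to give 25. Turned down for these reasons:
- π-Allylnickel intermediates isomerise by σ–π–σ shifts, so the two opposite alkene geometries would be lost.
- Head-to-tail coupling competes with head-to-head coupling.
- The allylic acetate and the allylic acrylate ester are ionised by the same metal.
- The stereocentres would again have to be made beforehand.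

Key step: step 16

Assumption: compounds 1, 5, 6, 8 and 14 are taken as commercial, and the ligand in step 16 is the enantiomer that gives (7R,8S); the sense of induction is to be established on the first run.

## Route

Step 1
Reactants: 1 5,6-dihydro-2H-pyran-2-one
Product: 2 3-iodo-5,6-dihydro-2H-pyran-2-one
Conditions: I2, pyridine, CH2Cl2, 0 °C to rt
Reagents that add atoms: iodine, II
Why: Johnson-type α-iodination of the enoate (pyridine addition, iodination, elimination); the ring holds C15 (the carbonyl carbon) cis to C6 and puts iodine on C4, trans to C6.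

Step 2
Reactants: 2 3-iodo-5,6-dihydro-2H-pyran-2-one
Product: 3 (2E)-2-iodopent-2-ene-1,5-diol
Conditions: iBu2AlH (3.5 equiv), CH2Cl2, −78 to 0 °C; Rochelle salt work-up
Reagents that add atoms: none
Why: Exhaustive 1,2-hydride reduction of the unsaturated lactone through the lactol opens the ring to the diol; the alkenyl iodide is inert and the ring-derived alkene geometry is kept.

Step 3
Reactants: 3 (2E)-2-iodopent-2-ene-1,5-diol
Product: 4 (2E)-5-{[tert-butyl(dimethyl)silyl]oxy}-2-iodopent-2-en-1-ol
Conditions: t-BuMe2SiCl (1.0 equiv), imidazole, CH2Cl2, −40 to 0 °C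
Reagents that add atoms: tert-butyl(chloro)dimethylsilane, CC(C)(C)[Si](C)(C)Cl
Why: Rate-controlled monosilylation; O7 is an unhindered primary hydroxyl, whereas O15 is flanked by the iodine on the same alkene carbon and by the cis C6 chain, so one equivalent of silyl chloride at low temperature should go to O7.

Step 4
Reactants: 5 triethyl phosphonoacetate; 6 2-bromo-1,1-dimethoxyethane
Product: 7 ethyl 2-(diethoxyphosphoryl)-4,4-dimethoxybutanoate (racemic)
Conditions: NaH, DMF, 0 °C; then 6, 90 °C
Reagents that add atoms: none
Why: C-alkylation of the sodium phosphonoacetate with the primary bromide (malonate-type alkylation); the acetal carries C8 at the aldehyde level through the later hydride and organometallic steps.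

Step 5
Reactants: 7 ethyl 2-(diethoxyphosphoryl)-4,4-dimethoxybutanoate; 8 prop-2-enal (acrolein)
Product: 9 ethyl (2E)-2-(2,2-dimethoxyethyl)penta-2,4-dienoate
Conditions: NaH, THF, 0 °C; then 8, −78 to 0 °C
Reagents that add atoms: none
Why: Horner–Wadsworth–Emmons olefination; with a conjugated aldehyde the α-substituted phosphonoacetate should give the (E)-enoate, ester trans to the vinyl group, which is the C14-trans-to-C2 geometry of C1=C10; the stereocentre of 7 disappears.

Step 6
Reactants: 9 ethyl (2E)-2-(2,2-dimethoxyethyl)penta-2,4-dienoate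
Product: 10 (2E)-2-(2,2-dimethoxyethyl)penta-2,4-dien-1-ol
Conditions: iBu2AlH (2.2 equiv), CH2Cl2, −78 °C
Reagents that add atoms: none
Why: 1,2-Reduction of the dienoate to the allylic alcohol (O14); the acetal is inert and the alkene geometry is untouched.

Step 7
Reactants: 10 (2E)-2-(2,2-dimethoxyethyl)penta-2,4-dien-1-ol
Product: 11 (2E)-2-(2,2-dimethoxyethyl)penta-2,4-dien-1-yl acetate
Conditions: Ac2O, pyridine, DMAP (cat.), CH2Cl2, 0 °C
Reagents that add atoms: acetic anhydride, CC(=O)OC(C)=O
Why: Standard acetylation; from here O14 carries its final acyl group, so O14 and O15 never have to be told apart.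

Step 8
Reactants: 11 (2E)-2-(2,2-dimethoxyethyl)penta-2,4-dien-1-yl acetate; 4 (2E)-5-{[tert-butyl(dimethyl)silyl]oxy}-2-iodopent-2-en-1-ol
Product: 13 (2E,6Z)-9-{[tert-butyl(dimethyl)silyl]oxy}-2-(2,2-dimethoxyethyl)-6-(hydroxymethyl)nona-2,6-dien-1-yl acetate, via alkylborane 12 (not isolated)
Conditions: 9-BBN-H, THF, 0 °C to rt; then 4, Pd(dppf)Cl2 (5 mol%), AsPh3, Cs2CO3, DMF/H2O, rt
Reagents that add atoms: none
Why: 9-BBN hydroborates the terminal vinyl group with boron on the terminal carbon C3 and leaves the trisubstituted alkene; the B-alkyl Suzuki–Miyaura coupling then forms C3–C4 with retention at the alkenyl iodide, and allylic acetates are known to survive these room-temperature conditions with alkenyl iodides.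

Step 9
Reactants: 14 2-(hydroxymethyl)prop-2-enoic acid
Product: 16 2-({[tert-butyl(diphenyl)silyl]oxy}methyl)prop-2-enoic acid, via silyl ester 15 (not isolated)
Conditions: t-BuPh2SiCl (2.2 equiv), imidazole, DMF, rt; then AcOH/THF/H2O, rt
Reagents that add atoms: tert-butyl(chloro)diphenylsilane, CC(C)(C)[Si](Cl)(c1ccccc1)c1ccccc1
Why: Double silylation followed by selective hydrolysis of the labile silyl ester; standard protection of a hydroxy acid.

Step 10
Reactants: 13 (2E,6Z)-9-{[tert-butyl(dimethyl)silyl]oxy}-2-(2,2-dimethoxyethyl)-6-(hydroxymethyl)nona-2,6-dien-1-yl acetate; 16 2-({[tert-butyl(diphenyl)silyl]oxy}methyl)prop-2-enoic acid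
Product: 17 (2E,6Z)-9-{[tert-butyl(dimethyl)silyl]oxy}-2-(2,2-dimethoxyethyl)-6-({[2-({[tert-butyl(diphenyl)silyl]oxy}methyl)prop-2-enoyl]oxy}methyl)nona-2,6-dien-1-yl acetate
Conditions: EDC·HCl, DMAP (cat.), CH2Cl2, 0 °C to rt
Reagents that add atoms: none
Why: Carbodiimide (Steglich) esterification of O15, the only free hydroxyl.

Step 11
Reactants: 17 the O15-acylated silyl ether from step 10
Product: 18 (2E,6Z)-2-(2,2-dimethoxyethyl)-9-hydroxy-6-({[2-({[tert-butyl(diphenyl)silyl]oxy}methyl)prop-2-enoyl]oxy}methyl)nona-2,6-dien-1-yl acetate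
Conditions: HF·pyridine, pyridine, THF, 0 °C
Reagents that add atoms: none
Why: Buffered HF·pyridine cleaves the primary alkyl tert-butyldimethylsilyl ether much faster than the tert-butyldiphenylsilyl ether; acetal and esters are untouched.

Step 12
Reactants: 18 the C7 alcohol from step 11
Product: 19 (2E,6Z)-2-(2,2-dimethoxyethyl)-9-oxo-6-({[2-({[tert-butyl(diphenyl)silyl]oxy}methyl)prop-2-enoyl]oxy}methyl)nona-2,6-dien-1-yl acetate
Conditions: Dess–Martin periodinane, pyridine, CH2Cl2, 0 °C to rt
Reagents that add atoms: none
Why: Dess–Martin oxidation under buffered conditions should give the β,γ-unsaturated C7 aldehyde without conjugation; it is used crude.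

Step 13
Reactants: 19 the C7 aldehyde from step 12
Product: 20 methyl (5Z,9E)-10-[(acetyloxy)methyl]-3-hydroxy-12,12-dimethoxy-2-methylidene-6-({[2-({[tert-butyl(diphenyl)silyl]oxy}methyl)prop-2-enoyl]oxy}methyl)dodeca-5,9-dienoate (racemic at the carbinol carbon C7)
Conditions: iBu2AlH, N-methylmorpholine N-oxide, methyl propiolate, THF, 0 °C; then 19, 0 °C to rt
Reagents that add atoms: methyl propiolate, C#CC(=O)OC
Why: Vinylalumination; hydroalumination of the propiolate gives an α-alumino acrylate that adds to the aldehyde as a non-basic equivalent of the Morita–Baylis–Hillman reaction and installs C11, C12 and C13 at once; the new carbinol centre is racemic and is erased in step 14.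

Step 14
Reactants: 20 the racemic carbinol from step 13
Product: 21 methyl (2Z,5Z,9E)-10-[(acetyloxy)methyl]-2-(bromomethyl)-12,12-dimethoxy-6-({[2-({[tert-butyl(diphenyl)silyl]oxy}methyl)prop-2-enoyl]oxy}methyl)dodeca-2,5,9-trienoate
Conditions: N-bromosuccinimide, Me2S, CH2Cl2, 0 °C to rt
Reagents that add atoms: N-bromosuccinimide, BrN1C(=O)CCC1=O
Why: Corey–Kim-type activation of the allylic alcohol and bromide attack with allylic transposition (SN2′) should give the primary 2-(bromomethyl)enoate, by precedent the Z isomer; the geometry of this alkene does not matter for step 16.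

Step 15
Reactants: 21 the allylic bromide acetal from step 14
Product: 22 methyl (2Z,5Z,9E)-10-[(acetyloxy)methyl]-2-(bromomethyl)-12-oxo-6-({[2-({[tert-butyl(diphenyl)silyl]oxy}methyl)prop-2-enoyl]oxy}methyl)dodeca-2,5,9-trienoate
Conditions: In(OTf)3 (2 mol%), acetone/H2O, rt
Reagents that add atoms: water, O
Why: Lewis-acid-catalysed acetal hydrolysis under near-neutral conditions should free the C8 aldehyde without moving the C1=C10 double bond into conjugation; 22 is used at once.

Step 16
Reactants: 22 the bromo aldehyde from step 15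
Product: 25 [(3aR,5Z,9E,11aS)-10-[(acetyloxy)methyl]-3-methylidene-2-oxo-2,3,3a,4,7,8,11,11a-octahydrocyclodeca[b]furan-6-yl]methyl 2-({[tert-butyl(diphenyl)silyl]oxy}methyl)prop-2-enoate, via trimethylsilyl ether 23 (not isolated), via hydroxy ester 24 (not isolated)
Conditions: CrCl2 (15 mol%), 1,8-bis(4-isopropyl-4,5-dihydro-1,3-oxazol-2-yl)-3,6-diphenyl-9H-carbazole (17 mol%, used as whichever enantiomer delivers 7R,8S), Mn, Me3SiCl, iPr2NEt (cat.), THF, rt, slow addition of 22 (final 2 mM); then 1 M HCl, THF, rt
Reagents that add atoms: none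
Why: Proposed new method: divalent chromium (CrCl2 with the carbazole bis(oxazoline) ligand, regenerated by Mn) reduces the allylic bromide of 22 in two one-electron steps to a trivalent allylchromium species, which equilibrates by 1,3-metallotropic shift so that both alkene isomers of 22 converge, and then adds through its γ-carbon C7 to the C8 aldehyde in a six-membered chair transition state; Me3SiCl releases chromium as the silyl ether 23, and the acid cleaves the silyl group and lets O8 close onto the C12 ester (24 to 25). The closest known reaction types are the intermolecular enantioselective chromium-catalysed 2-(alkoxycarbonyl)allylation of aldehydes with this ligand class, which gives trans-β,γ-disubstituted α-methylene-γ-butyrolactones, and the racemic CrCl2-mediated intramolecular version that closes ten-membered germacranolide rings; the proposal merges the two. Ring A is closed by attack of C7 on the aldehyde carbon in a 10-exo-trig mode, ring B by a 5-exo-trig acyl substitution with loss of methanol. C7 and C8 are set together: the anti relation (H7 and H8 trans) should follow from the chair transition state with the C6 chain pseudo-equatorial on the allyl unit, and the absolute configuration (7R,8S) from the ligand, which shields one face of the aldehyde. The step needs γ- over α-attack (secured by the cyclic transition state), aldehyde over acrylate and acetate (allylchromium reagents add only to aldehydes) and ring closure over oligomerisation (slow addition at high dilution, with the two trisubstituted alkenes already fixing the turns of the chain).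

Step 17
Reactants: 25 the silyl-protected macrolactone from step 16
Product: 26 [(3aR,5Z,9E,11aS)-10-[(acetyloxy)methyl]-3-methylidene-2-oxo-2,3,3a,4,7,8,11,11a-octahydrocyclodeca[b]furan-6-yl]methyl 2-(hydroxymethyl)prop-2-enoate (CNP0126545.1)
Conditions: Bu4NF, AcOH (1:1), THF, 0 °C to rt
Reagents that add atoms: none
Why: Fluoride cleavage of the silyl ether, buffered with acetic acid so that no alkoxide is free to add to the two Michael acceptors or to shift the esters; the stereocentres and alkenes are not touched.

## Compound list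

1 | 5,6-dihydro-2H-pyran-2-one | O=C1C=CCCO1 | starting material
2 | 3-iodo-5,6-dihydro-2H-pyran-2-one | O=C1C(I)=CCCO1 | intermediate
3 | (2E)-2-iodopent-2-ene-1,5-diol | OC/C(I)=C\CCO | intermediate
4 | (2E)-5-{[tert-butyl(dimethyl)silyl]oxy}-2-iodopent-2-en-1-ol | OC/C(I)=C\CCO[Si](C)(C)C(C)(C)C | intermediate
5 | triethyl phosphonoacetate | CCOC(=O)CP(=O)(OCC)OCC | starting material
6 | 2-bromo-1,1-dimethoxyethane | COC(CBr)OC | starting material
7 | ethyl 2-(diethoxyphosphoryl)-4,4-dimethoxybutanoate (racemic) | CCOC(=O)C(CC(OC)OC)P(=O)(OCC)OCC | intermediate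
8 | prop-2-enal (acrolein) | C=CC=O | starting material
9 | ethyl (2E)-2-(2,2-dimethoxyethyl)penta-2,4-dienoate | CCOC(=O)/C(CC(OC)OC)=C/C=C | intermediate
10 | (2E)-2-(2,2-dimethoxyethyl)penta-2,4-dien-1-ol | OC/C(CC(OC)OC)=C/C=C | intermediate
11 | (2E)-2-(2,2-dimethoxyethyl)penta-2,4-dien-1-yl acetate | CC(=O)OC/C(CC(OC)OC)=C/C=C | intermediate
12 | (2E)-5-(9-borabicyclo[3.3.1]nonan-9-yl)-2-(2,2-dimethoxyethyl)pent-2-en-1-yl acetate | CC(=O)OC/C(CC(OC)OC)=C/CCB1C2CCCC1CCC2 | intermediate (not isolated)
13 | (2E,6Z)-9-{[tert-butyl(dimethyl)silyl]oxy}-2-(2,2-dimethoxyethyl)-6-(hydroxymethyl)nona-2,6-dien-1-yl acetate | CC(=O)OC/C(CC(OC)OC)=C/CC/C(CO)=C/CCO[Si](C)(C)C(C)(C)C | intermediate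
14 | 2-(hydroxymethyl)prop-2-enoic acid | C=C(CO)C(=O)O | starting material
15 | tert-butyl(diphenyl)silyl 2-({[tert-butyl(diphenyl)silyl]oxy}methyl)prop-2-enoate | C=C(CO[Si](c1ccccc1)(c1ccccc1)C(C)(C)C)C(=O)O[Si](c1ccccc1)(c1ccccc1)C(C)(C)C | intermediate (not isolated)
16 | 2-({[tert-butyl(diphenyl)silyl]oxy}methyl)prop-2-enoic acid | C=C(CO[Si](c1ccccc1)(c1ccccc1)C(C)(C)C)C(=O)O | intermediate
17 | (2E,6Z)-9-{[tert-butyl(dimethyl)silyl]oxy}-2-(2,2-dimethoxyethyl)-6-({[2-({[tert-butyl(diphenyl)silyl]oxy}methyl)prop-2-enoyl]oxy}methyl)nona-2,6-dien-1-yl acetate | CC(=O)OC/C(CC(OC)OC)=C/CC/C(COC(=O)C(=C)CO[Si](c1ccccc1)(c1ccccc1)C(C)(C)C)=C/CCO[Si](C)(C)C(C)(C)C | intermediate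
18 | (2E,6Z)-2-(2,2-dimethoxyethyl)-9-hydroxy-6-({[2-({[tert-butyl(diphenyl)silyl]oxy}methyl)prop-2-enoyl]oxy}methyl)nona-2,6-dien-1-yl acetate | CC(=O)OC/C(CC(OC)OC)=C/CC/C(COC(=O)C(=C)CO[Si](c1ccccc1)(c1ccccc1)C(C)(C)C)=C/CCO | intermediate
19 | (2E,6Z)-2-(2,2-dimethoxyethyl)-9-oxo-6-({[2-({[tert-butyl(diphenyl)silyl]oxy}methyl)prop-2-enoyl]oxy}methyl)nona-2,6-dien-1-yl acetate | CC(=O)OC/C(CC(OC)OC)=C/CC/C(COC(=O)C(=C)CO[Si](c1ccccc1)(c1ccccc1)C(C)(C)C)=C/CC=O | intermediate
20 | methyl (5Z,9E)-10-[(acetyloxy)methyl]-3-hydroxy-12,12-dimethoxy-2-methylidene-6-({[2-({[tert-butyl(diphenyl)silyl]oxy}methyl)prop-2-enoyl]oxy}methyl)dodeca-5,9-dienoate (racemic at the carbinol carbon) | CC(=O)OC/C(CC(OC)OC)=C/CC/C(COC(=O)C(=C)CO[Si](c1ccccc1)(c1ccccc1)C(C)(C)C)=C/CC(O)C(=C)C(=O)OC | intermediate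
21 | methyl (2Z,5Z,9E)-10-[(acetyloxy)methyl]-2-(bromomethyl)-12,12-dimethoxy-6-({[2-({[tert-butyl(diphenyl)silyl]oxy}methyl)prop-2-enoyl]oxy}methyl)dodeca-2,5,9-trienoate | CC(=O)OC/C(CC(OC)OC)=C/CC/C(COC(=O)C(=C)CO[Si](c1ccccc1)(c1ccccc1)C(C)(C)C)=C/C/C=C(\CBr)C(=O)OC | intermediate
22 | methyl (2Z,5Z,9E)-10-[(acetyloxy)methyl]-2-(bromomethyl)-12-oxo-6-({[2-({[tert-butyl(diphenyl)silyl]oxy}methyl)prop-2-enoyl]oxy}methyl)dodeca-2,5,9-trienoate | CC(=O)OC/C(CC=O)=C/CC/C(COC(=O)C(=C)CO[Si](c1ccccc1)(c1ccccc1)C(C)(C)C)=C/C/C=C(\CBr)C(=O)OC | intermediate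
23 | methyl 2-[(1R,2S,4E,8Z)-4-[(acetyloxy)methyl]-8-({[2-({[tert-butyl(diphenyl)silyl]oxy}methyl)prop-2-enoyl]oxy}methyl)-2-[(trimethylsilyl)oxy]cyclodeca-4,8-dien-1-yl]prop-2-enoate | C=C(CO[Si](c2ccccc2)(c2ccccc2)C(C)(C)C)C(=O)OC/C1=C\C[C@H](C(=C)C(=O)OC)[C@@H](O[Si](C)(C)C)C/C(COC(C)=O)=C\CC1 | intermediate (not isolated)
24 | methyl 2-[(1R,2S,4E,8Z)-4-[(acetyloxy)methyl]-8-({[2-({[tert-butyl(diphenyl)silyl]oxy}methyl)prop-2-enoyl]oxy}methyl)-2-hydroxycyclodeca-4,8-dien-1-yl]prop-2-enoate | C=C(CO[Si](c2ccccc2)(c2ccccc2)C(C)(C)C)C(=O)OC/C1=C\C[C@H](C(=C)C(=O)OC)[C@@H](O)C/C(COC(C)=O)=C\CC1 | intermediate (not isolated)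
25 | [(3aR,5Z,9E,11aS)-10-[(acetyloxy)methyl]-3-methylidene-2-oxo-2,3,3a,4,7,8,11,11a-octahydrocyclodeca[b]furan-6-yl]methyl 2-({[tert-butyl(diphenyl)silyl]oxy}methyl)prop-2-enoate | C=C(CO[Si](c3ccccc3)(c3ccccc3)C(C)(C)C)C(=O)OC/C1=C\C[C@@H]2C(=C)C(=O)O[C@H]2C/C(COC(C)=O)=C\CC1 | intermediate
26 | [(3aR,5Z,9E,11aS)-10-[(acetyloxy)methyl]-3-methylidene-2-oxo-2,3,3a,4,7,8,11,11a-octahydrocyclodeca[b]furan-6-yl]methyl 2-(hydroxymethyl)prop-2-enoate (CNP0126545.1) | C=C(CO)C(=O)OC/C1=C\C[C@@H]2C(=C)C(=O)O[C@H]2C/C(COC(C)=O)=C\CC1 | target

## Step count and least certain steps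

Total: 17 steps. Longest linear sequence: 13 steps (steps 4 to 8 and 10 to 17).

**Step 16 (key step, proposed new method).** Three processes may defeat it. Oligomerisation can outrun ring closure, because the ten-membered ring is strained. Enantiofacial discrimination may be insufficient, because the ligand was developed for bimolecular additions and the tether may override it. The β,γ-unsaturated aldehyde may drift into conjugation before it is attacked. Fallback, with known chemistry: from 22, the ring closure is run with stoichiometric CrCl2 in THF/DMF at high dilution, the established racemic mode of this reaction, with acidic work-up. This should give 25 together with its (3aS,11aR)-enantiomer F1, through the racemic hydroxy ester (24 and its enantiomer F2). The enantiomers are separated by preparative chromatography on a chiral stationary phase, and the route is rejoined at 25.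

**Step 13.** The aldehyde may enolise and isomerise to the conjugated enal, or be reduced by residual hydride, before the alane adds, since the alane is a weak nucleophile. Fallback: from 19, aldol addition of the lithium enolate of methyl 3-(phenylselanyl)propanoate (LiN(iPr)2, THF, −78 °C), which is fast at low temperature, gives the β-hydroxy selenide F3. Oxidation (H2O2, pyridine) and syn-elimination of the selenoxide lead to 20.

**Step 8.** Hydroboration may lose regiocontrol on the conjugated diene, and zerovalent palladium may ionise the allylic acetate in competition with oxidative addition. Fallback that avoids both the diene and the borane, from 7: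
- Horner–Wadsworth–Emmons reaction with 3-{[tert-butyl(dimethyl)silyl]oxy}propanal (NaH, THF) gives the enoate F4.
- iBu2AlH gives the allylic alcohol F5, and Ac2O/pyridine the acetate F6.
- HF·pyridine gives the primary alcohol F7, and PPh3/I2/imidazole the iodide F8.
- Zinc insertion (Zn, LiCl, THF) gives the alkylzinc iodide F9.
- Negishi coupling with 4 (Pd2(dba)3, SPhos, THF; a second equivalent of F9 covers the free hydroxyl) gives 13.

**Step 3.** Silylation may be poorly site-selective, giving silylation at O15 or at both oxygens, because both hydroxyls are primary. Fallback that differentiates the two oxygens by oxidation level, from 2: aminolysis with Me3Al and N,O-dimethylhydroxylamine hydrochloride opens the lactone to the hydroxy amide F10, in which O7 is the only hydroxyl. Silylation (t-BuMe2SiCl, imidazole) gives F11, iBu2AlH at −78 °C gives the aldehyde F12, and NaBH4/CeCl3 gives 4.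

Further compounds
F1 | step 16 | (3aS,11aR)-enantiomer of 25 | C=C(CO[Si](c3ccccc3)(c3ccccc3)C(C)(C)C)C(=O)OC/C1=C\C[C@H]2C(=C)C(=O)O[C@@H]2C/C(COC(C)=O)=C\CC1
F2 | step 16 | (1S,2R)-enantiomer of 24 | C=C(CO[Si](c2ccccc2)(c2ccccc2)C(C)(C)C)C(=O)OC/C1=C\C[C@@H](C(=C)C(=O)OC)[C@H](O)C/C(COC(C)=O)=C\CC1
F3 | step 13 | methyl (5Z,9E)-10-[(acetyloxy)methyl]-3-hydroxy-12,12-dimethoxy-2-[(phenylselanyl)methyl]-6-({[2-({[tert-butyl(diphenyl)silyl]oxy}methyl)prop-2-enoyl]oxy}methyl)dodeca-5,9-dienoate (mixture of diastereomers) | CC(=O)OC/C(CC(OC)OC)=C/CC/C(COC(=O)C(=C)CO[Si](c1ccccc1)(c1ccccc1)C(C)(C)C)=C/CC(O)C(C[Se]c1ccccc1)C(=O)OC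
F4 | step 8 | ethyl (2E)-5-{[tert-butyl(dimethyl)silyl]oxy}-2-(2,2-dimethoxyethyl)pent-2-enoate | CCOC(=O)/C(CC(OC)OC)=C/CCO[Si](C)(C)C(C)(C)C
F5 | step 8 | (2E)-5-{[tert-butyl(dimethyl)silyl]oxy}-2-(2,2-dimethoxyethyl)pent-2-en-1-ol | OC/C(CC(OC)OC)=C/CCO[Si](C)(C)C(C)(C)C
F6 | step 8 | (2E)-5-{[tert-butyl(dimethyl)silyl]oxy}-2-(2,2-dimethoxyethyl)pent-2-en-1-yl acetate | CC(=O)OC/C(CC(OC)OC)=C/CCO[Si](C)(C)C(C)(C)C
F7 | step 8 | (2E)-2-(2,2-dimethoxyethyl)-5-hydroxypent-2-en-1-yl acetate | CC(=O)OC/C(CC(OC)OC)=C/CCO
F8 | step 8 | (2E)-2-(2,2-dimethoxyethyl)-5-iodopent-2-en-1-yl acetate | CC(=O)OC/C(CC(OC)OC)=C/CCI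
F9 | step 8 | {(3E)-4-[(acetyloxy)methyl]-6,6-dimethoxyhex-3-en-1-yl}(iodo)zinc | CC(=O)OC/C(CC(OC)OC)=C/CC[Zn]I
F10 | step 3 | (2E)-5-hydroxy-2-iodo-N-methoxy-N-methylpent-2-enamide | CON(C)C(=O)/C(I)=C\CCO
F11 | step 3 | (2E)-5-{[tert-butyl(dimethyl)silyl]oxy}-2-iodo-N-methoxy-N-methylpent-2-enamide | CON(C)C(=O)/C(I)=C\CCO[Si](C)(C)C(C)(C)C
F12 | step 3 | (2E)-5-{[tert-butyl(dimethyl)silyl]oxy}-2-iodopent-2-enal | O=C/C(I)=C\CCO[Si](C)(C)C(C)(C)C
A1 | alternative 1 | metathesis precursor: (7R,8S)-trans-α-methylene-γ-butyrolactone with an allyl group on C7 and, on C8, the C9–C10(C14H2OAc)=C1–C2–C3–C4(=CH2)–C15H2O-acyl chain | C=CC[C@@H]1C(=C)C(=O)O[C@H]1C/C(COC(C)=O)=C\CCC(=C)COC(=O)C(=C)CO[Si](c1ccccc1)(c1ccccc1)C(C)(C)C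
A2 | alternative 2 | oxy-Cope substrate: 1-vinylcyclohexan-1-ol (C10) with the C5 alkenyl group cis to the vinyl group, the C7 alkenyl group and the C8 silyl ether trans | C=C[C@]1(O)C[C@H](O[Si](C)(C)C(C)(C)C)[C@@H](C(=C)CO[Si](C)(C)C(C)(C)C)C[C@@H]1C(=C)COCc1ccc(OC)cc1
A3 | alternative 2 | ten-membered enol triflate at C10 (C9 and C2 cis, C3 and C6 trans) | FC(F)(F)S(=O)(=O)O/C1=C/CC/C(COCc2ccc(OC)cc2)=C/C[C@H](C(=C)CO[Si](C)(C)C(C)(C)C)[C@@H](O[Si](C)(C)C(C)(C)C)C1
A4 | alternative 3 | bis(allylic bromide): (7R,8S)-trans-lactone with C2 and C3 as bromomethyl termini | BrC/C(COC(=O)C(=C)CO[Si](c1ccccc1)(c1ccccc1)C(C)(C)C)=C/C[C@@H]2C(=C)C(=O)O[C@H]2C/C(COC(C)=O)=C\CBr
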